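Ring C is cut at O1–C8a and C4–C4a. The ether oxygen and the ketone carbon sit on neighbouring carbons of ring A, between the C5 oxygen and the C8 geranyl group, so an aryne spanning C4a and C8a can take up both in one operation: the alkoxide of an anti β-hydroxy ester that already carries C2 and C3 adds through oxygen, and the C4a carbanion then closes onto the ester. The aryne precursor is a geranylated ortho-silylaryl triflate built from phloroglucinol by two directed metalations; the ester comes from an auxiliary-controlled anti glycolate aldol and carries the C3 oxygen as an allyl ether, which cannot migrate to the alkoxide or be cleaved by fluoride.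

Key step: step 10

Assumption: in step 8 the activated aldehyde is taken to attack the enolate face opposite the benzyl group of the sulfur-chelated enolate, which makes the (S)-auxiliary the source of the (2R,3R) adduct; if the sense proved opposite, the (R)-auxiliary would be used.
Assumption: (allyloxy)acetic acid, (S)-4-benzyl-1,3-oxazolidine-2-thione and 4-(allyloxy)benzaldehyde are taken as catalogue compounds; geranyl stands for (2E)-3,7-dimethylocta-2,6-dien-1-yl and allyl for prop-2-en-1-yl.

Step 1
Reactants: 1 phloroglucinol
Product: 2 3,5-bis(methoxymethoxy)phenol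
Conditions: MOMCl (2.0 equiv), i-Pr2NEt, DMF, 0 °C to rt
Reagents that add atoms: chloromethyl methyl ether, COCCl
Why: Williamson-type O-alkylation of the phenoxide by the α-chloro ether; the three hydroxyls are equivalent, so two equivalents of reagent should give the bis-ether as the main component of a statistical mixture, from which it is separated by chromatography while the mono-ether is resubmitted.

Step 2
Reactants: 2 3,5-bis(methoxymethoxy)phenol
Product: 3 3,5-bis(methoxymethoxy)phenyl N,N-diethylcarbamate
Conditions: NaH, THF, 0 °C; Et2NCOCl, rt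
Reagents that add atoms: N,N-diethylcarbamoyl chloride, CCN(CC)C(=O)Cl
Why: O-acylation of the sodium phenoxide by the carbamoyl chloride should proceed cleanly and puts the strongest oxygen-based directing group on the one oxygen that later becomes the triflate.

Step 3
Reactants: 3 3,5-bis(methoxymethoxy)phenyl N,N-diethylcarbamate
Product: 5 3,5-bis(methoxymethoxy)-2-(trimethylsilyl)phenyl N,N-diethylcarbamate, via aryllithium 4 (not isolated)
Conditions: s-BuLi, TMEDA, THF, −78 °C; TMSCl, −78 °C to rt
Reagents that add atoms: chlorotrimethylsilane, C[Si](C)(C)Cl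
Why: Directed ortho-metalation: the carbamate outranks the methoxymethyl ethers as a director and each of the two equivalent positions between it and an acetal oxygen is doubly activated, so lithiation should occur there in preference to the single site between the two acetals, and the aryllithium is silylated cold, before an anionic Fries rearrangement can set in.

Step 4
Reactants: 5 3,5-bis(methoxymethoxy)-2-(trimethylsilyl)phenyl N,N-diethylcarbamate; 6 geranyl bromide
Product: 9 2-geranyl-3,5-bis(methoxymethoxy)-6-(trimethylsilyl)phenyl N,N-diethylcarbamate, via aryllithium 7 (not isolated), via arylcopper 8 (not isolated)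
Conditions: s-BuLi, TMEDA, THF, −78 °C; CuBr·SMe2, −78 to −40 °C; 6, −78 to 0 °C
Reagents that add atoms: none
Why: A second directed ortho-metalation should take the one remaining position between the carbamate and an acetal oxygen (the silyl group blocks the other), and transmetalation to copper makes the aryl nucleophile soft enough to displace the primary allylic bromide in an SN2 sense, which should keep the chain linear and the E double bond intact.

Step 5
Reactants: 9 2-geranyl-3,5-bis(methoxymethoxy)-6-(trimethylsilyl)phenyl N,N-diethylcarbamate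
Product: 10 2-geranyl-3,5-bis(methoxymethoxy)-6-(trimethylsilyl)phenol
Conditions: LiAlH4, THF, 0 to 40 °C; aqueous potassium sodium tartrate work-up
Reagents that add atoms: none
Why: Reductive carbamate cleavage: hydride attacks the carbamate carbonyl and expels the phenoxide, which does not require access to the hindered aryl oxygen, and the non-acidic work-up avoids protodesilylation of the electron-rich aryl silane.

Step 6
Reactants: 10 2-geranyl-3,5-bis(methoxymethoxy)-6-(trimethylsilyl)phenol
Product: 11 2-geranyl-3,5-bis(methoxymethoxy)-6-(trimethylsilyl)phenyl trifluoromethanesulfonate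
Conditions: NaH, THF, 0 °C; PhNTf2, rt
Reagents that add atoms: N-phenylbis(trifluoromethanesulfonimide), O=S(=O)(N(c1ccccc1)S(=O)(=O)C(F)(F)F)C(F)(F)F
Why: O-sulfonylation of the sodium phenoxide with a mild triflating agent should give the ortho-silylaryl triflate, the standard fluoride-triggered aryne precursor, without exposing the aryl silane, the acetals or the alkenes to acid.

Step 7
Reactants: 12 (allyloxy)acetic acid; 13 (S)-4-benzyl-1,3-oxazolidine-2-thione
Product: 14 (S)-3-[(allyloxy)acetyl]-4-benzyl-1,3-oxazolidine-2-thione
Conditions: DCC, DMAP (cat.), CH2Cl2, 0 °C to rt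
Reagents that add atoms: none
Why: Carbodiimide activation with DMAP catalysis (Steglich-type acylation) should acylate the auxiliary at nitrogen, the thermodynamically preferred site, and leaves the allyl ether untouched.

Step 8
Reactants: 14 (S)-3-[(allyloxy)acetyl]-4-benzyl-1,3-oxazolidine-2-thione; 15 4-(allyloxy)benzaldehyde
Product: 17 (S)-3-{(2R,3R)-2-(allyloxy)-3-[4-(allyloxy)phenyl]-3-hydroxypropanoyl}-4-benzyl-1,3-oxazolidine-2-thione, via trichlorotitanium enolate 16 (not isolated)
Conditions: TiCl4 (1.1 equiv), i-Pr2NEt, CH2Cl2, −78 °C; then 15 premixed with TiCl4, −78 °C; NH4Cl quench at −78 °C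
Reagents that add atoms: none
Why: Soft enolisation gives the Z enolate held rigid on titanium by the thiocarbonyl and the ether oxygen, so the separately TiCl4-activated aldehyde can only react through an open transition state on the face away from the benzyl group, which should set both new centres (2R and 3R of the side chain) in the anti relationship (auxiliary-controlled titanium aldol, anti glycolate variant).

Step 9
Reactants: 17 (S)-3-{(2R,3R)-2-(allyloxy)-3-[4-(allyloxy)phenyl]-3-hydroxypropanoyl}-4-benzyl-1,3-oxazolidine-2-thione
Product: 18 methyl (2R,3R)-2-(allyloxy)-3-[4-(allyloxy)phenyl]-3-hydroxypropanoate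
Conditions: MeOH, imidazole, CH2Cl2, rt
Reagents that add atoms: methanol, CO
Why: The N-acyl oxazolidinethione is an activated amide, so imidazole-catalysed acyl transfer to methanol should release the methyl ester and the recoverable auxiliary at room temperature, without the strong base that would invite retro-aldol cleavage or epimerisation at C2.

Step 10
Reactants: 11 2-geranyl-3,5-bis(methoxymethoxy)-6-(trimethylsilyl)phenyl trifluoromethanesulfonate; 18 methyl (2R,3R)-2-(allyloxy)-3-[4-(allyloxy)phenyl]-3-hydroxypropanoate
Product: 21 (2R,3R)-3-(allyloxy)-2-[4-(allyloxy)phenyl]-8-geranyl-5,7-bis(methoxymethoxy)chroman-4-one, via sodium alkoxide 19 (not isolated), via aryne 20 (not isolated)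
Conditions: 18, NaH (1.05 equiv), THF, 0 °C; then 11 (1.3 equiv), CsF, 18-crown-6, THF, −20 °C to rt; AcOH quench at −20 °C
Reagents that add atoms: none
Why: Proposed new method: fluoride attacks silicon and the aryl anion so formed expels triflate to give benzyne 20, whose C8a carbon takes up alkoxide 19 so that the negative charge appears at C4a, next to the C5 oxygen; this carbanion adds to the methyl ester and methoxide leaves, which forms O1–C8a and C4–C4a in one operation. The closest known reactions are the fluoride-mediated annulation of arynes with methyl salicylates to xanthones and the O-arylation of alcohols and alkoxides by arynes, but an aliphatic β-hydroxy ester has not been used as the two-point partner. Ring C closes by 6-exo-trig attack of the C4a carbanion on the ester carbonyl. No stereocentre is formed: C2 keeps its configuration because its C–O bond is never broken, and C3 carries an allyl ether that can neither migrate to the neighbouring alkoxide nor be removed by fluoride. The step needs regioselective addition to an unsymmetrical aryne, and the inductively withdrawing C5 acetal oxygen secures it by directing the nucleophile to the distal carbon C8a, against the weaker steric bias of the C8 geranyl arm. THF as an aprotic medium, complete deprotonation of the alcohol and low temperature are chosen so that acyl capture outruns protonation of the carbanion and retro-aldol cleavage of the alkoxide.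

Step 11
Reactants: 21 (2R,3R)-3-(allyloxy)-2-[4-(allyloxy)phenyl]-8-geranyl-5,7-bis(methoxymethoxy)chroman-4-one
Product: 23 (2R,3R)-8-geranyl-3,5,7-trihydroxy-2-(4-hydroxyphenyl)chroman-4-one, via bis(propenyl) ether 22 (not isolated)
Conditions: [Ir(cod)(PMePh2)2]PF6 (cat., activated with H2, then degassed), THF, rt; then 2 M HCl, MeOH, 40 °C
Reagents that add atoms: none
Why: The cationic iridium hydride moves the terminal double bond of both allyl ethers into conjugation with oxygen (allyl-to-propenyl isomerisation) and ignores the trisubstituted alkenes of the geranyl chain, after which dilute methanolic HCl hydrolyses the two enol ethers and the two phenolic acetals in the same pot; no base is present, so C2 and C3 of the base-sensitive dihydroflavonol should keep their configuration.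

Compound list
1 | phloroglucinol (benzene-1,3,5-triol) | Oc1cc(O)cc(O)c1 | starting material
2 | 3,5-bis(methoxymethoxy)phenol | COCOc1cc(O)cc(OCOC)c1 | intermediate
3 | 3,5-bis(methoxymethoxy)phenyl N,N-diethylcarbamate | CCN(CC)C(=O)Oc1cc(OCOC)cc(OCOC)c1 | intermediate
4 | [2-(diethylcarbamoyloxy)-4,6-bis(methoxymethoxy)phenyl]lithium | [Li]c1c(OC(=O)N(CC)CC)cc(OCOC)cc1OCOC | intermediate
5 | 3,5-bis(methoxymethoxy)-2-(trimethylsilyl)phenyl N,N-diethylcarbamate | CCN(CC)C(=O)Oc1cc(OCOC)cc(OCOC)c1[Si](C)(C)C | intermediate
6 | geranyl bromide, (2E)-1-bromo-3,7-dimethylocta-2,6-diene | CC(C)=CCC/C(C)=C/CBr | starting material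
7 | [2-(diethylcarbamoyloxy)-4,6-bis(methoxymethoxy)-3-(trimethylsilyl)phenyl]lithium | [Li]c1c(OCOC)cc(OCOC)c([Si](C)(C)C)c1OC(=O)N(CC)CC | intermediate
8 | [2-(diethylcarbamoyloxy)-4,6-bis(methoxymethoxy)-3-(trimethylsilyl)phenyl]copper | [Cu]c1c(OCOC)cc(OCOC)c([Si](C)(C)C)c1OC(=O)N(CC)CC | intermediate
9 | 2-geranyl-3,5-bis(methoxymethoxy)-6-(trimethylsilyl)phenyl N,N-diethylcarbamate | CCN(CC)C(=O)Oc1c(C/C=C(\C)CCC=C(C)C)c(OCOC)cc(OCOC)c1[Si](C)(C)C | intermediate
10 | 2-geranyl-3,5-bis(methoxymethoxy)-6-(trimethylsilyl)phenol | Oc1c(C/C=C(\C)CCC=C(C)C)c(OCOC)cc(OCOC)c1[Si](C)(C)C | intermediate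
11 | 2-geranyl-3,5-bis(methoxymethoxy)-6-(trimethylsilyl)phenyl trifluoromethanesulfonate | C[Si](C)(C)c1c(OCOC)cc(OCOC)c(C/C=C(\C)CCC=C(C)C)c1OS(=O)(=O)C(F)(F)F | intermediate
12 | (allyloxy)acetic acid | C=CCOCC(=O)O | starting material
13 | (S)-4-benzyl-1,3-oxazolidine-2-thione | S=C1N[C@@H](Cc2ccccc2)CO1 | starting material
14 | (S)-3-[(allyloxy)acetyl]-4-benzyl-1,3-oxazolidine-2-thione | C=CCOCC(=O)N1C(=S)OC[C@@H]1Cc1ccccc1 | intermediate
15 | 4-(allyloxy)benzaldehyde | C=CCOc1ccc(C=O)cc1 | starting material
16 | trichlorotitanium (Z)-enolate of 14 (allyloxy cis to the titanium-bound oxygen) | C=CCO/C=C(\O[Ti](Cl)(Cl)Cl)N1C(=S)OC[C@@H]1Cc1ccccc1 | intermediate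
17 | (S)-3-{(2R,3R)-2-(allyloxy)-3-[4-(allyloxy)phenyl]-3-hydroxypropanoyl}-4-benzyl-1,3-oxazolidine-2-thione | O=C([C@H](OCC=C)[C@H](O)c1ccc(OCC=C)cc1)N1C(=S)OC[C@@H]1Cc1ccccc1 | intermediate
18 | methyl (2R,3R)-2-(allyloxy)-3-[4-(allyloxy)phenyl]-3-hydroxypropanoate | COC(=O)[C@H](OCC=C)[C@H](O)c1ccc(OCC=C)cc1 | intermediate
19 | sodium alkoxide of 18 (deprotonated at the C3 hydroxyl, 2R,3R) | COC(=O)[C@H](OCC=C)[C@H]([O-])c1ccc(OCC=C)cc1.[Na+] | intermediate
20 | 3-geranyl-4,6-bis(methoxymethoxy)benzyne (1,2-didehydrobenzene) | COCOC1=CC(OCOC)=C(C/C=C(\C)CCC=C(C)C)C#C1 | intermediate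
21 | (2R,3R)-3-(allyloxy)-2-[4-(allyloxy)phenyl]-8-geranyl-5,7-bis(methoxymethoxy)chroman-4-one | CC(C)=CCC/C(C)=C/Cc1c(OCOC)cc(OCOC)c2c1O[C@H](c1ccc(OCC=C)cc1)[C@@H](OCC=C)C2=O | intermediate
22 | (2R,3R)-8-geranyl-5,7-bis(methoxymethoxy)-3-[(E)-prop-1-enyloxy]-2-{4-[(E)-prop-1-enyloxy]phenyl}chroman-4-one | CC(C)=CCC/C(C)=C/Cc1c(OCOC)cc(OCOC)c2c1O[C@H](c1ccc(O/C=C/C)cc1)[C@@H](O/C=C/C)C2=O | intermediate
23 | (2R,3R)-8-geranyl-3,5,7-trihydroxy-2-(4-hydroxyphenyl)chroman-4-one | CC(C)=CCC/C(C)=C/Cc1c(O)cc(O)c2c1O[C@H](c1ccc(O)cc1)[C@@H](O)C2=O | target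

Total step count: 11. Longest linear sequence: 8 steps (steps 1 to 6, 10 and 11).

Steps most likely to fail

Step 10. The C4a carbanion may pick up a proton before it reaches the ester, the alkoxide may fragment by retro-aldol cleavage, or the methoxide set free may open ring C of the product. The fallback divides the two bond formations and uses known reactions only. From 11 and 18, the aryne is generated in the presence of the neutral alcohol (KF, 18-crown-6, THF, −20 °C); this is an established O–H insertion that ends with protonation at C4a and needs no free alkoxide. It should give the aryl ether methyl (2R,3R)-2-(allyloxy)-3-[4-(allyloxy)phenyl]-3-[2-geranyl-3,5-bis(methoxymethoxy)phenoxy]propanoate F1. The ester is then cleaved under near-neutral conditions (Me3SnOH, 1,2-dichloroethane, 70 °C) to (2R,3R)-2-(allyloxy)-3-[4-(allyloxy)phenyl]-3-[2-geranyl-3,5-bis(methoxymethoxy)phenoxy]propanoic acid F2. Friedel–Crafts cycliacylation of the trioxygenated ring through the mixed trifluoroacetic anhydride (TFAA, 2,6-di-tert-butylpyridine, CH2Cl2, 0 °C) closes ring C at C4a, the only free position ortho to the ether oxygen, and rejoins the route at 21.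

Step 4. The hindered arylcopper may attack the tertiary end of the allylic bromide (allylic transposition), or the alkylation may stall. The fallback makes the carbon–carbon bond by palladium catalysis. From 5, the same lithiation is quenched with iodine to give 2-iodo-3,5-bis(methoxymethoxy)-6-(trimethylsilyl)phenyl N,N-diethylcarbamate F3. Geranyl bromide 6 is converted with Bu3SnLi (THF, −78 °C) into tributyl(geranyl)stannane F4. Stille coupling of F3 with F4 (Pd2(dba)3, AsPh3, DMF, 60 °C), in which reductive elimination from the allylpalladium intermediate occurs at the less hindered terminus, rejoins the route at 9.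

Step 8. Anti or facial selectivity may erode with the electron-rich aromatic aldehyde, or the benzylic titanium alkoxide may ionise under the excess Lewis acid. The fallback replaces auxiliary control by a reagent-controlled Mukaiyama aldol. From 12, esterification with ethanethiol (DCC, DMAP) gives S-ethyl 2-(allyloxy)ethanethioate F5. Enolisation and silylation (LDA, TMSCl, THF, −78 °C) give the silyl ketene thioacetal (Z)-2-(allyloxy)-1-(ethylthio)-1-(trimethylsilyloxy)ethene F6. Addition of F6 to aldehyde 15, promoted by Sn(OTf)2, a proline-derived chiral diamine (the enantiomer that delivers the 2R,3R series) and Bu2Sn(OAc)2 in CH2Cl2 at −78 °C, is a reaction type known to give anti adducts from α-alkoxy thioester acetals. It should give S-ethyl (2R,3R)-2-(allyloxy)-3-[4-(allyloxy)phenyl]-3-hydroxypropanethioate F7. Methanolysis of the thioester assisted by AgOCOCF3 (MeOH, rt) rejoins the route at 18.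

Further compounds
F1 | step 10 | methyl (2R,3R)-2-(allyloxy)-3-[4-(allyloxy)phenyl]-3-[2-geranyl-3,5-bis(methoxymethoxy)phenoxy]propanoate | COC(=O)[C@H](OCC=C)[C@H](Oc1cc(OCOC)cc(OCOC)c1C/C=C(\C)CCC=C(C)C)c1ccc(OCC=C)cc1
F2 | step 10 | (2R,3R)-2-(allyloxy)-3-[4-(allyloxy)phenyl]-3-[2-geranyl-3,5-bis(methoxymethoxy)phenoxy]propanoic acid | OC(=O)[C@H](OCC=C)[C@H](Oc1cc(OCOC)cc(OCOC)c1C/C=C(\C)CCC=C(C)C)c1ccc(OCC=C)cc1
F3 | step 4 | 2-iodo-3,5-bis(methoxymethoxy)-6-(trimethylsilyl)phenyl N,N-diethylcarbamate | CCN(CC)C(=O)Oc1c(I)c(OCOC)cc(OCOC)c1[Si](C)(C)C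
F4 | step 4 | tributyl[(2E)-3,7-dimethylocta-2,6-dien-1-yl]stannane | CC(C)=CCC/C(C)=C/C[Sn](CCCC)(CCCC)CCCC
F5 | step 8 | S-ethyl 2-(allyloxy)ethanethioate | C=CCOCC(=O)SCC
F6 | step 8 | (Z)-2-(allyloxy)-1-(ethylthio)-1-(trimethylsilyloxy)ethene | C=CCO/C=C(\SCC)O[Si](C)(C)C
F7 | step 8 | S-ethyl (2R,3R)-2-(allyloxy)-3-[4-(allyloxy)phenyl]-3-hydroxypropanethioate | CCSC(=O)[C@H](OCC=C)[C@H](O)c1ccc(OCC=C)cc1
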